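## Plan

Numbering used: ring C1 (OAc), C2 (OAng), C3 (Me)/C4 (epoxide), C5, C6; chain C7(=C14H2)–C8(OH)–C9–C10(OAng)–C11(OH)Me2.

1. Cuts, in retrosynthetic order: the C11 O–Si bond; the C10 ester C–O bond together with the C8–H bond (Evans–Tishchenko with angelic aldehyde); C9–C10 (aldol); the O1–acetyl bond; C8–C9 (MeLi on a lactone); the O2–angeloyl bond; the epoxide C–O bonds; C2–H; and O1–C1, which leads back to a keto acid from (R)-carvone.
2. Feature behind the key step: O1, C1, C6, C7 and C8 form a five-atom chain on one face of the six-membered ring. C8 at the acid level can therefore close a cis-fused α-methylene-γ-butyrolactone onto C1 of the carvone enone and place O1 on the hindered face, cis to the C6–C7 bond.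
3. Forward order: the carvone ring is kept; isopropenyl CH3 becomes CO2H (C8); lactone ring (key step); C2–OH; epoxide ring; O2 angelate; the lactone is opened by MeLi to the C8 methyl ketone and O1 is acetylated; C9–C10 aldol; the Tishchenko step brings in the second angeloyl unit; desilylation.
4. Stereochemistry: C6 from (R)-carvone; C1 from the tether; C2, C3 and C4 by relay from the lactone; C10 from a chiral zinc catalyst; C8 by 1,3-anti hydride transfer from C10.
5. C8 is used three times: as the tether that delivers O1, as the acyl carbon that accepts C9, and as the hydride acceptor that frees the C8 hydroxyl while the C10 angelate is formed.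
6. Only the tertiary C11 hydroxyl carries a protecting group.

Key step: step 4

Assumption: the (S,S)-ProPhenol–dizinc catalyst is taken to add the C9 zinc enolate to the Re face of aldehyde 17, as for simple methyl ketones with α-branched aldehydes; if the sense were the reverse, the (R,R)-ligand would be used.

## Route

Step 1
Reactants: 1 (R)-(−)-carvone
Product: 2 10-chlorocarvone [(5R)-5-(3-chloroprop-1-en-2-yl)-2-methylcyclohex-2-en-1-one]
Conditions: Ca(OCl)2, CO2 (dry ice), CH2Cl2/H2O, 0 °C
Reagents that add atoms: calcium hypochlorite, [Ca+2].[O-]Cl.[O-]Cl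
Why: Ene-type allylic chlorination by hypochlorous acid made in situ should attack only the electron-rich isopropenyl alkene and, as the allyl shift is degenerate, place chlorine on the former methyl carbon (future C8) without touching C6.

Step 2
Reactants: 2 10-chlorocarvone
Product: 3 2-[(1R)-4-methyl-5-oxocyclohex-3-en-1-yl]prop-2-enal
Conditions: NMO, NaHCO3, NaI (cat.), MeCN, 50 °C
Reagents that add atoms: N-methylmorpholine N-oxide, C[N+]1([O-])CCOCC1
Why: Amine N-oxide oxidation of an activated halide (Ganem/Kornblum type): O-alkylation of the N-oxide by the allylic chloride and loss of N-methylmorpholine should give the enal, with SN2 and SN2' paths leading to the same product.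

Step 3
Reactants: 3 2-[(1R)-4-methyl-5-oxocyclohex-3-en-1-yl]prop-2-enal
Product: 4 2-[(1R)-4-methyl-5-oxocyclohex-3-en-1-yl]prop-2-enoic acid
Conditions: NaClO2, NaH2PO4, 2-methyl-2-butene, t-BuOH/H2O, 0 °C to rt
Reagents that add atoms: sodium chlorite, [Na+].[O-]Cl=O
Why: Pinnick oxidation takes an enal to the acrylic acid without touching the alkenes or the enone once hypochlorous acid is scavenged.

Step 4
Reactants: 4 2-[(1R)-4-methyl-5-oxocyclohex-3-en-1-yl]prop-2-enoic acid
Product: 6 cis-fused keto lactone (3aS,7aR)-6-methyl-3-methylidene-3a,4-dihydro-1-benzofuran-2,7(3H,7aH)-dione, via lithium trans-1-iodo keto carboxylate 5 (not isolated)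
Conditions: LiHMDS (2.2 equiv), THF, −78 °C; I2 (1.05 equiv), −78 °C; DMPU, −78 °C to rt
Reagents that add atoms: none
Why: LiHMDS first forms the lithium carboxylate and then removes a C1 proton under kinetic control to give the cross-conjugated C1=C2 dienolate; iodine traps it at C1 as the α'-iodo ketone 5, and the C8 carboxylate displaces iodide from C1 in an intramolecular SN2 reaction. The closest known reaction types are the halolactonisation of keto acids through their α-halo ketones and the hypervalent-iodine lactonisation of 5-oxo acids to keto-γ-lactones. The five-membered lactone ring (O1–C1–C6–C7–C8) closes in the 5-exo-tet mode. The new stereocentre C1 is controlled by the tether: the carboxylate hangs from C7 on C6 and can reach the back side of the C1–I bond only on the face of the C6–C7 bond, so the lactone is cis-fused (1R), and iodide in the flask should epimerise any cis iodide to the reactive trans one. The step needs α' (C1) and not γ (C5) functionalisation, which kinetic deprotonation at −78 °C secures, and substitution ahead of loss of HI to a phenol, which the fast five-membered closure in the presence of DMPU should secure.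

Step 5
Reactants: 6 cis-fused keto lactone
Product: 7 allylic alcohol (3aS,7S,7aR)-7-hydroxy-6-methyl-3-methylidene-3a,4,7,7a-tetrahydro-1-benzofuran-2(3H)-one (C2–OH cis to O1)
Conditions: NaBH4, CeCl3·7H2O, MeOH, −78 °C
Reagents that add atoms: none
Why: Luche 1,2-reduction: hydride should add to C2 from the convex face, anti to the pseudo-axial C1–O bond of the cis-fused lactone (Felkin–Anh polar effect), so that the new C2 hydroxyl is cis to O1, and at −78 °C the cerium-modified borohydride should leave the conjugated lactone alone.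

Step 6
Reactants: 7 allylic alcohol
Product: 8 epoxy alcohol (lactone 7 with a 3,4-epoxide on the face of the C2 hydroxyl; 1R,2R,3R,4S,6S)
Conditions: VO(acac)2 (cat.), t-BuOOH, CH2Cl2, 0 °C to rt
Reagents that add atoms: tert-butyl hydroperoxide, CC(C)(C)OO
Why: Vanadium-catalysed hydroxyl-directed epoxidation delivers the peroxide oxygen to the C3=C4 bond from the face of the C2 hydroxyl, which sets C3 and C4 syn to O2, while the electron-poor exocyclic alkene is inert.

Step 7
Reactants: 8 epoxy alcohol; 9 angelic acid [(Z)-2-methylbut-2-enoic acid]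
Product: 11 C2 angelate of epoxy lactone 8 (1R,2R,3S,4S,6S), via angelic 2,4,6-trichlorobenzoic anhydride 10 (not isolated)
Conditions: 9, 2,4,6-trichlorobenzoyl chloride, Et3N, toluene, rt; then 8, 80 °C
Reagents that add atoms: none
Why: Yamaguchi esterification through the mixed anhydride without DMAP acylates the only free hydroxyl and is the usual way to keep the Z geometry of an angelate.

Step 8
Reactants: 11 C2 angelate lactone
Product: 13 hydroxy methyl ketone (ring as in 11 with free C1–OH; C6 bears C7(=CH2)–C8(=O)–CH3), via lithium lactolate 12 (not isolated)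
Conditions: MeLi (1.05 equiv), THF, −78 °C; sat. aq NH4Cl, −78 °C to rt
Reagents that add atoms: methyllithium, [Li]C
Why: Mono-addition of an organolithium to a γ-lactone at −78 °C stops at the cyclic lithium hemiketal, which opens to the methyl ketone on work-up and frees O1; the unhindered five-membered lactone carbonyl should react well ahead of the hindered, conjugated secondary angelate.

Step 9
Reactants: 13 hydroxy methyl ketone
Product: 14 C1 acetate of 13 (1R,2R,3S,4S,6S)
Conditions: Ac2O, Et3N, DMAP (cat.), CH2Cl2, 0 °C
Reagents that add atoms: acetic anhydride, CC(=O)OC(C)=O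
Why: Standard acylation of the single free secondary hydroxyl; closure of O1 onto C14 would be a disfavoured 5-endo-trig process, so the enone should survive.

Step 10
Reactants: 15 methyl 2-hydroxy-2-methylpropanoate
Product: 16 methyl 2-methyl-2-[(triethylsilyl)oxy]propanoate
Conditions: TESOTf, 2,6-lutidine, CH2Cl2, 0 °C
Reagents that add atoms: triethylsilyl trifluoromethanesulfonate, CC[Si](CC)(CC)OS(=O)(=O)C(F)(F)F
Why: A silyl triflate with a hindered base silylates a tertiary alcohol quickly.

Step 11
Reactants: 16 methyl 2-methyl-2-[(triethylsilyl)oxy]propanoate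
Product: 17 2-methyl-2-[(triethylsilyl)oxy]propanal
Conditions: DIBAL-H, CH2Cl2, −78 °C; aq Rochelle salt
Reagents that add atoms: none
Why: Partial reduction of an α-silyloxy ester by DIBAL-H at −78 °C stops at the aluminium hemiacetal, which gives the non-enolisable aldehyde on work-up.

Step 12
Reactants: 14 acetate methyl ketone; 17 2-methyl-2-[(triethylsilyl)oxy]propanal
Product: 18 (10R)-β-hydroxy ketone (C8 ketone, C10–OH, C11–OTES; ring as in 14)
Conditions: (S,S)-ProPhenol (15 mol%), Et2Zn (30 mol%), Ph3P=S (15 mol%), 4 Å MS, THF, 0 °C; 17 (3 equiv)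
Reagents that add atoms: none
Why: Direct catalytic asymmetric aldol addition with a dinuclear zinc–ProPhenol catalyst, a reaction type established for vinyl methyl ketones and α-branched aldehydes: the zinc enolate can form only at the C9 methyl group, the aldehyde cannot enolise, and the catalyst, not the remote ring, sets C10 (Re-face addition, 10R).

Step 13
Reactants: 9 angelic acid
Product: 19 (Z)-2-methylbut-2-en-1-ol
Conditions: LiAlH4, Et2O, 0 °C
Reagents that add atoms: none
Why: Hydride reduction of the unsaturated acid gives the allylic alcohol with the Z geometry kept.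

Step 14
Reactants: 19 (Z)-2-methylbut-2-en-1-ol
Product: 20 angelic aldehyde [(Z)-2-methylbut-2-enal]
Conditions: Dess–Martin periodinane, NaHCO3, CH2Cl2, 0 °C; solution used at once
Reagents that add atoms: none
Why: Buffered Dess–Martin oxidation at 0 °C is neutral and fast, which should keep the labile Z geometry of the enal.

Step 15
Reactants: 18 (10R)-β-hydroxy ketone; 20 angelic aldehyde
Product: 22 11-O-triethylsilyl ether of the target (8R,10R; C8–OH free, C10–OAng), via C10 hemiacetal 21 (not isolated)
Conditions: SmI2 (30 mol%) premixed with 20 (6 equiv), THF, −10 °C, dark; then 18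
Reagents that add atoms: none
Why: Evans–Tishchenko reduction: the C10 hydroxyl and the aldehyde form a hemiacetal that, bound to samarium(III) together with the C8 ketone, transfers its hydride to C8 through a chair-like six-membered transition state, which sets C8 anti to C10 (8R) and leaves the aldehyde carbon as the C10 angelate and the C8 hydroxyl free.

Step 16
Reactants: 22 11-O-triethylsilyl ether of the target
Product: 23 CNP0105552.1 (target)
Conditions: HF·pyridine, pyridine, THF, 0 °C to rt
Reagents that add atoms: none
Why: Buffered HF·pyridine cleaves the tertiary triethylsilyl ether without base, so the epoxide, the three esters and the Z alkenes should survive and no acyl group should migrate.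

## Compound list

1 | (R)-(−)-carvone, (5R)-2-methyl-5-(prop-1-en-2-yl)cyclohex-2-en-1-one | C=C(C)[C@@H]1CC=C(C)C(=O)C1 | starting material
2 | 10-chlorocarvone, (5R)-5-(3-chloroprop-1-en-2-yl)-2-methylcyclohex-2-en-1-one | C=C(CCl)[C@@H]1CC=C(C)C(=O)C1 | intermediate
3 | 2-[(1R)-4-methyl-5-oxocyclohex-3-en-1-yl]prop-2-enal | C=C(C=O)[C@@H]1CC=C(C)C(=O)C1 | intermediate
4 | 2-[(1R)-4-methyl-5-oxocyclohex-3-en-1-yl]prop-2-enoic acid | C=C(C(=O)O)[C@@H]1CC=C(C)C(=O)C1 | intermediate
5 | lithium 2-[(1S,6S)-6-iodo-4-methyl-5-oxocyclohex-3-en-1-yl]prop-2-enoate (iodine trans to the acrylate; not isolated) | [Li+].[O-]C(=O)C(=C)[C@@H]1CC=C(C)C(=O)[C@H]1I | intermediate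
6 | (3aS,7aR)-6-methyl-3-methylidene-3a,4-dihydro-1-benzofuran-2,7(3H,7aH)-dione (cis-fused keto lactone) | O=C1O[C@H]2C(=O)C(C)=CC[C@H]2C1=C | intermediate
7 | (3aS,7S,7aR)-7-hydroxy-6-methyl-3-methylidene-3a,4,7,7a-tetrahydro-1-benzofuran-2(3H)-one | O=C1O[C@H]2[C@@H](O)C(C)=CC[C@H]2C1=C | intermediate
8 | epoxy alcohol: lactone 7 with a 3,4-epoxide syn to the C2 hydroxyl (1R,2R,3R,4S,6S) | O=C1O[C@H]2[C@@H](O)[C@@]3(C)O[C@H]3C[C@H]2C1=C | intermediate
9 | angelic acid, (Z)-2-methylbut-2-enoic acid | C/C=C(/C)C(=O)O | starting material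
10 | angelic 2,4,6-trichlorobenzoic anhydride (not isolated) | C/C=C(/C)C(=O)OC(=O)c1c(Cl)cc(Cl)cc1Cl | intermediate
11 | C2 angelate of epoxy lactone 8 (1R,2R,3S,4S,6S) | O=C1O[C@H]2[C@@H](OC(=O)/C(C)=C\C)[C@@]3(C)O[C@H]3C[C@H]2C1=C | intermediate
12 | lithium lactolate from MeLi addition to C8 of 11 (C8 configuration not defined; not isolated) | [Li+].[O-]C1(C)O[C@H]2[C@@H](OC(=O)/C(C)=C\C)[C@@]3(C)O[C@H]3C[C@H]2C1=C | intermediate
13 | hydroxy methyl ketone: C1–OH, C2–OAng, 3,4-epoxide, C6–C7(=CH2)–C8(=O)–CH3 (1R,2R,3S,4S,6S) | C=C(C(C)=O)[C@@H]1C[C@@H]2O[C@]2(C)[C@H](OC(=O)/C(C)=C\C)[C@@H]1O | intermediate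
14 | C1 acetate of 13 (1R,2R,3S,4S,6S) | C=C(C(C)=O)[C@@H]1C[C@@H]2O[C@]2(C)[C@H](OC(=O)/C(C)=C\C)[C@@H]1OC(C)=O | intermediate
15 | methyl 2-hydroxy-2-methylpropanoate | COC(=O)C(C)(C)O | starting material
16 | methyl 2-methyl-2-[(triethylsilyl)oxy]propanoate | COC(=O)C(C)(C)O[Si](CC)(CC)CC | intermediate
17 | 2-methyl-2-[(triethylsilyl)oxy]propanal | O=CC(C)(C)O[Si](CC)(CC)CC | intermediate
18 | (10R)-β-hydroxy ketone: C8 ketone, C10–OH, C11–OTES, ring as in 14 | C=C(C(=O)C[C@@H](O)C(C)(C)O[Si](CC)(CC)CC)[C@@H]1C[C@@H]2O[C@]2(C)[C@H](OC(=O)/C(C)=C\C)[C@@H]1OC(C)=O | intermediate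
19 | (Z)-2-methylbut-2-en-1-ol | OC/C(C)=C\C | intermediate
20 | angelic aldehyde, (Z)-2-methylbut-2-enal | O=C/C(C)=C\C | intermediate
21 | hemiacetal of the C10 hydroxyl of 18 with 20, drawn as the free hemiacetal (samarium-bound; not isolated) | C=C(C(=O)C[C@@H](OC(O)/C(C)=C\C)C(C)(C)O[Si](CC)(CC)CC)[C@@H]1C[C@@H]2O[C@]2(C)[C@H](OC(=O)/C(C)=C\C)[C@@H]1OC(C)=O | intermediate
22 | 11-O-triethylsilyl ether of the target (1R,2R,3S,4S,6S,8R,10R) | C=C([C@H](O)C[C@@H](OC(=O)/C(C)=C\C)C(C)(C)O[Si](CC)(CC)CC)[C@@H]1C[C@@H]2O[C@]2(C)[C@H](OC(=O)/C(C)=C\C)[C@@H]1OC(C)=O | intermediate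
23 | CNP0105552.1 (1R,2R,3S,4S,6S,8R,10R) | C=C([C@H](O)C[C@@H](OC(=O)/C(C)=C\C)C(C)(C)O)[C@@H]1C[C@@H]2O[C@]2(C)[C@H](OC(=O)/C(C)=C\C)[C@@H]1OC(C)=O | target

## Step count and risks

Total step count: 16. Longest linear sequence: 12 steps (steps 1–9, 12, 15, 16).

Steps most likely to fail:

1. Step 15. The Z enal may isomerise to the E enal before or during hydride transfer, hydride transfer from the conjugated hemiacetal may be slow, the β-hydroxy ketone may undergo retro-aldol cleavage, or the acyl group may migrate from O10 to O8. Fallback, setting out from 18 and returning at 23: directed reduction with Me4NBH(OAc)3 (MeCN/AcOH, −30 °C, Evans–Saksena reduction) would give the anti-8,10-diol F1. TESOTf/2,6-lutidine at −78 °C would silylate the less hindered allylic C8 hydroxyl to give the 8-O-triethylsilyl ether F2. Yamaguchi esterification with 9 would give the C10 angelate bis-silyl ether F3. HF·pyridine would then remove both silyl groups and give 23.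

2. Step 8. Methyllithium may also attack the angelate carbonyl, add a second time after early collapse of the lactolate, or the angeloyl group may migrate from O2 to the O1 alkoxide. Fallback, setting out from 11 and returning at 13: the aluminium amide from AlMe3 and MeNHOMe·HCl (CH2Cl2, 0 °C) would open only the lactone to the hydroxy Weinreb amide F4. MeMgBr (THF, −78 °C) would then add once to the chelated amide and give 13.

3. Step 4. The α'-iodo ketone may lose HI and aromatise to a phenol, iodination may occur at C5 through the extended enolate, or enolate and iodide may couple before the carboxylate closes the ring. Fallback, setting out from 4 and returning at 6: hydroxylation of the same dianion with 2-(phenylsulfonyl)-3-phenyloxaziridine (THF, −78 °C) should put oxygen on C1 anti to the C6 substituent and give the trans-α'-hydroxy keto acid F5. Mitsunobu lactonisation (PPh3, DIAD, THF, 0 °C) would then close the lactone with inversion at C1 and give 6.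

Further compounds
F1 | step 15 | anti-8,10-diol (8R,10R), C11–OTES, ring as in 14 | C=C([C@H](O)C[C@@H](O)C(C)(C)O[Si](CC)(CC)CC)[C@@H]1C[C@@H]2O[C@]2(C)[C@H](OC(=O)/C(C)=C\C)[C@@H]1OC(C)=O
F2 | step 15 | 8-O-triethylsilyl ether of F1 | C=C([C@H](O[Si](CC)(CC)CC)C[C@@H](O)C(C)(C)O[Si](CC)(CC)CC)[C@@H]1C[C@@H]2O[C@]2(C)[C@H](OC(=O)/C(C)=C\C)[C@@H]1OC(C)=O
F3 | step 15 | 8,11-bis-O-triethylsilyl ether of 23 | C=C([C@H](O[Si](CC)(CC)CC)C[C@@H](OC(=O)/C(C)=C\C)C(C)(C)O[Si](CC)(CC)CC)[C@@H]1C[C@@H]2O[C@]2(C)[C@H](OC(=O)/C(C)=C\C)[C@@H]1OC(C)=O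
F4 | step 8 | hydroxy Weinreb amide: 13 with C8(=O)N(OMe)Me in place of the methyl ketone | C=C(C(=O)N(C)OC)[C@@H]1C[C@@H]2O[C@]2(C)[C@H](OC(=O)/C(C)=C\C)[C@@H]1O
F5 | step 4 | trans-α'-hydroxy keto acid (C1–OH trans to the acrylic acid on C6) | C=C(C(=O)O)[C@@H]1CC=C(C)C(=O)[C@H]1O
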